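The route rests on disconnecting the cyclopentanone at C1–C7a (indene numbering: C1 carries the methyl group, C7a is the ring-fusion carbon beside the C6=C7 double bond). In the precursor C7a is an allylic ring CH2 of a cyclohexene, 1,5 to the diazo carbon of an α-diazo ethyl ketone on C3a. One dirhodium-carbenoid C–H insertion closes the five-membered ring with retention, sets C7a and C1 and gives the trans ring fusion. The cyclohexene, with its two adjacent quaternary carbons C4 and C5, comes from a ring-contracting Ireland–Claisen rearrangement of a δ-lactone that carries a dienyl group on its carbinol carbon.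

Key step: step 13

Remark: compounds 4–16 are carried as mixtures of epimers at the ester α-carbon (the later C4 of the target). This centre becomes planar in the ketene acetal of step 11, so its descriptor is left open in names and SMILES.

Step 1
Reactants: 1 methyl butanoate
Product: 2 1-methoxy-1-(trimethylsilyloxy)but-1-ene (E/Z mixture)
Conditions: LiN(iPr)2, THF, −78 °C; Me3SiCl, −78 °C → rt
Reagents that add atoms: chlorotrimethylsilane C[Si](C)(C)Cl
Why: Kinetic ester enolisation and O-silylation is the standard route to ketene silyl acetals, and the E/Z ratio is immaterial because this carbon is made planar again in step 11.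

Step 2
Reactants: 2 1-methoxy-1-(trimethylsilyloxy)but-1-ene; 3 cyclohex-2-en-1-one
Product: 4 methyl 2-[(1R)-3-(trimethylsilyloxy)cyclohex-2-en-1-yl]butanoate
Conditions: chiral oxazaborolidinium catalyst (B-o-tolyl oxazaborolidine from diphenylprolinol, protonated with HNTf2, 20 mol%, enantiomer chosen for the 1R adduct), Ph3P=O, toluene, −20 °C
Reagents that add atoms: none
Why: In this catalytic enantioselective Mukaiyama–Michael addition the chiral boron Lewis acid shields one face of the enone so that C1 should form with R configuration, and silyl transfer leaves the regiodefined silyl enol ether.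

Step 3
Reactants: 4 methyl 2-[(1R)-3-(trimethylsilyloxy)cyclohex-2-en-1-yl]butanoate
Product: 5 methyl 2-[(1R,2S)-2-ethyl-3-oxocyclohexyl]butanoate
Conditions: BnMe3N+ F− (anhydrous), EtI, 4 Å sieves, THF, −78 °C → rt
Reagents that add atoms: iodoethane CCI
Why: Fluoride unmasks the enolate regiospecifically at C2 without touching the ester, and alkylation should occur anti to the C1 substituent to give the trans (2S) ketone (regiospecific alkylation of a silyl enol ether).

Step 4
Reactants: 5 methyl 2-[(1R,2S)-2-ethyl-3-oxocyclohexyl]butanoate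
Product: 7 methyl 2-[(1R,2S)-2-ethyl-3-oxocyclohex-4-en-1-yl]butanoate, via silyl enol ether 6 (not isolated)
Conditions: LiN(iPr)2, Me3SiCl, THF, −78 °C; then Pd(OAc)2 (1.05 equiv), MeCN, rt
Reagents that add atoms: none
Why: Kinetic deprotonation takes the ring CH2 rather than the ethyl-bearing CH, and Saegusa–Ito dehydrosilylation of that silyl enol ether places the enone on the side away from the stereocentres.

Step 5
Reactants: 7 methyl 2-[(1R,2S)-2-ethyl-3-oxocyclohex-4-en-1-yl]butanoate
Product: 8 methyl 2-[(1R,2S)-2,3-diethyl-3-hydroxycyclohex-4-en-1-yl]butanoate (C3 epimers)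
Conditions: EtMgBr, CeCl3 (anhydrous), THF, −78 °C; aq. NH4Cl
Reagents that add atoms: ethylmagnesium bromide CC[Mg]Br
Why: With CeCl3 the Grignard reagent adds to the enone in the 1,2 sense and spares the ester at low temperature, and the configuration of the new carbinol is irrelevant because the next step removes it.

Step 6
Reactants: 8 methyl 2-[(1R,2S)-2,3-diethyl-3-hydroxycyclohex-4-en-1-yl]butanoate
Product: 9 methyl 2-[(1R,2S)-2,3-diethyl-5-oxocyclohex-3-en-1-yl]butanoate
Conditions: pyridinium chlorochromate C5H5NH[CrO3Cl], 4 Å sieves, CH2Cl2, rt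
Reagents that add atoms: none
Why: In this oxidative 1,3-transposition (Babler–Dauben type) the chromate ester of the tertiary allylic alcohol undergoes a [3,3] shift and is oxidised to the transposed β-ethyl enone.

Step 7
Reactants: 9 methyl 2-[(1R,2S)-2,3-diethyl-5-oxocyclohex-3-en-1-yl]butanoate
Product: 11 (1S,5R,6S)-1,4,6,7-tetraethyl-2-oxabicyclo[3.3.1]non-7-en-3-one, via hydroxy ester 10 (not isolated)
Conditions: EtMgBr, CeCl3 (anhydrous), THF, −78 °C → 40 °C; aq. NH4Cl
Reagents that add atoms: ethylmagnesium bromide CC[Mg]Br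
Why: Grignard 1,2-addition should follow the axial trajectory anti to the ester-bearing side chain, so the new tertiary alkoxide is cis to that arm and closes the bridged δ-lactone on warming, and only this cis adduct can lactonise.

Step 8
Reactants: 11 (1S,5R,6S)-1,4,6,7-tetraethyl-2-oxabicyclo[3.3.1]non-7-en-3-one
Product: 13 (2S,4R)-2,5-diethyl-6-oxo-4-[(3S)-4-oxohexan-3-yl]oxane-2-carbaldehyde, via secondary ozonide 12 (not isolated)
Conditions: O3, CH2Cl2, −78 °C; then Me2S, −78 °C → rt
Reagents that add atoms: ozone [O-][O+]=O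
Why: Ozonolysis of the only C=C opens the carbocycle and unveils the ethyl ketone and the aldehyde in one operation, leaving a δ-lactone whose C4 side chain and C2 formyl group are cis by construction.

Step 9
Reactants: 14 diethyl [(2E)-3-phenylprop-2-en-1-yl]phosphonate
Product: 15 diethyl [(1E)-1-phenylpent-1-en-3-yl]phosphonate (racemic)
Conditions: n-BuLi, THF, −78 °C; then EtI, −78 → 0 °C
Reagents that add atoms: iodoethane CCI
Why: Allylic phosphonate carbanions are alkylated at the α-carbon, which gives the α-ethyl cinnamyl phosphonate whose stereocentre is lost in the next step.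

Step 10
Reactants: 13 (2S,4R)-2,5-diethyl-6-oxo-4-[(3S)-4-oxohexan-3-yl]oxane-2-carbaldehyde; 15 diethyl [(1E)-1-phenylpent-1-en-3-yl]phosphonate
Product: 16 (4R,6S)-3,6-diethyl-6-[(1E,3E)-2-ethyl-4-phenylbuta-1,3-dien-1-yl]-4-[(3S)-4-oxohexan-3-yl]oxan-2-one
Conditions: LiN(SiMe3)2, THF, −78 °C (15); then 13, −78 °C → rt
Reagents that add atoms: none
Why: Horner–Wadsworth–Emmons olefination of the non-enolisable aldehyde by the conjugation-stabilised carbanion should place the bulky lactone carbon trans to the styryl group (E), the ketone being far less electrophilic than the aldehyde.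

Step 11
Reactants: 16 (4R,6S)-3,6-diethyl-6-[(1E,3E)-2-ethyl-4-phenylbuta-1,3-dien-1-yl]-4-[(3S)-4-oxohexan-3-yl]oxan-2-one
Product: 19 (1R,2S,6R)-1,2,4-triethyl-6-[(3S)-4-oxohexan-3-yl]-2-[(E)-2-phenylethenyl]cyclohex-3-ene-1-carboxylic acid, via bis-silyl ketene acetal 17 (not isolated), via rearranged silyl ester 18 (not isolated)
Conditions: LiN(iPr)2 (3.5 equiv), Me3SiCl/Et3N, THF, −78 °C → 65 °C; then 1 M HCl
Reagents that add atoms: none
Why: In this ring-contracting Ireland–Claisen rearrangement of a lactone ketene silyl acetal the six-membered ring enforces a boat transition state in which the dienyl group on C6 reaches the α-carbon from its own face, so the C6 configuration and the E geometry should be transferred to the two new quaternary centres (C1 R, C2 S), while the ketone rides through as its silyl enol ether.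

Step 12
Reactants: 19 (1R,2S,6R)-1,2,4-triethyl-6-[(3S)-4-oxohexan-3-yl]-2-[(E)-2-phenylethenyl]cyclohex-3-ene-1-carboxylic acid
Product: 21 (1R,2S,6R)-6-[(3S)-5-diazo-4-oxohexan-3-yl]-1,2,4-triethyl-2-[(E)-2-phenylethenyl]cyclohex-3-ene-1-carboxylic acid, via trifluoroacetyl ketone 20 (not isolated)
Conditions: LiN(SiMe3)2 (3.3 equiv), THF, −78 °C; CF3CO2CH2CF3; then MsN3, Et3N, H2O, MeCN, rt; dilute HCl
Reagents that add atoms: methanesulfonyl azide CS(=O)(=O)N=[N+]=[N-]
Why: In this detrifluoroacetylative diazo transfer the ethyl ketone is enolised kinetically at its CH2 (the carboxylate is inert), C-trifluoroacetylated and converted by the sulfonyl azide into the α-diazo ketone.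

Step 13
Reactants: 21 (1R,2S,6R)-6-[(3S)-5-diazo-4-oxohexan-3-yl]-1,2,4-triethyl-2-[(E)-2-phenylethenyl]cyclohex-3-ene-1-carboxylic acid
Product: 24 (1S,3S,3aR,4R,5S,7aR)-3,4,5,7-tetraethyl-1-methyl-2-oxo-5-[(E)-2-phenylethenyl]-2,3,3a,4,5,7a-hexahydro-1H-indene-4-carboxylic acid, via silyl ester of the diazo acid 22 (not isolated), via silyl ester of the cyclised acid 23 (not isolated)
Conditions: BSA, CH2Cl2, rt; then Rh2(O2CCPh3)4 (1 mol%), CH2Cl2, −40 °C → rt, slow addition; then MeOH, DBU, rt; aq. citric acid
Reagents that add atoms: none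
Why: After in situ silylation of the acid (to exclude O–H insertion), loss of N2 gives an electrophilic dirhodium carbenoid at the future C1, which inserts into the allylic C–H of the future C7a through a concerted three-centre transition state with retention. The closest known reaction type is the dirhodium-catalysed intramolecular 1,5 C–H insertion of α-diazo ketones to cyclopentanones. The cyclopentanone closes in the five-membered mode (carbenoid carbon onto the C–H carbon four atoms away), which is preferred over four- and six-membered alternatives, and the only other 1,5 C–H bond is a primary one. C7a is set by the choice of hydrogen: the side chain should be equatorial (the axial conformer has a 1,3-diaxial clash with the C5 ethyl group), so the carbenoid reaches the pseudo-equatorial C–H trans to it and the trans ring fusion should result; C1 should form with methyl trans to the C7a–C7 bond in a chair-like transition state, and DBU then equilibrates C1 and C3 to the all-trans arrangement expected to be the most stable. The step needs insertion to win over 1,2-hydride shift from the methyl group and over cyclopropanation of the C6=C7 alkene: bulky triphenylacetate ligands and low temperature disfavour the hydride shift, and cyclopropanation would require an axial side chain and a bridged bicyclo[3.3.1] transition state.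

Compound list
1 | methyl butanoate | CCCC(=O)OC | starting material
2 | 1-methoxy-1-(trimethylsilyloxy)but-1-ene (E/Z mixture) | CCC=C(OC)O[Si](C)(C)C | intermediate
3 | cyclohex-2-en-1-one | O=C1C=CCCC1 | starting material
4 | methyl 2-[(1R)-3-(trimethylsilyloxy)cyclohex-2-en-1-yl]butanoate | CCC(C(=O)OC)[C@@H]1CCCC(O[Si](C)(C)C)=C1 | intermediate
5 | methyl 2-[(1R,2S)-2-ethyl-3-oxocyclohexyl]butanoate | CC[C@@H]1C(=O)CCC[C@H]1C(CC)C(=O)OC | intermediate
6 | methyl 2-[(1R,2S)-2-ethyl-3-(trimethylsilyloxy)cyclohex-3-en-1-yl]butanoate | CC[C@@H]1C(O[Si](C)(C)C)=CCC[C@H]1C(CC)C(=O)OC | intermediate (not isolated)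
7 | methyl 2-[(1R,2S)-2-ethyl-3-oxocyclohex-4-en-1-yl]butanoate | CC[C@@H]1C(=O)C=CC[C@H]1C(CC)C(=O)OC | intermediate
8 | methyl 2-[(1R,2S)-2,3-diethyl-3-hydroxycyclohex-4-en-1-yl]butanoate (C3 epimers) | CC[C@@H]1C(O)(CC)C=CC[C@H]1C(CC)C(=O)OC | intermediate
9 | methyl 2-[(1R,2S)-2,3-diethyl-5-oxocyclohex-3-en-1-yl]butanoate | CC[C@@H]1C(CC)=CC(=O)C[C@H]1C(CC)C(=O)OC | intermediate
10 | methyl 2-[(1R,2S,5S)-2,3,5-triethyl-5-hydroxycyclohex-3-en-1-yl]butanoate | CC[C@@H]1C(CC)=C[C@](O)(CC)C[C@H]1C(CC)C(=O)OC | intermediate (not isolated)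
11 | (1S,5R,6S)-1,4,6,7-tetraethyl-2-oxabicyclo[3.3.1]non-7-en-3-one | CC[C@@]12C=C(CC)[C@@H](CC)[C@@H](C1)C(CC)C(=O)O2 | intermediate
12 | secondary ozonide of 11 (1,2,4-trioxolane across C7 and C8) | CC[C@@]12C3OOC(CC)(O3)[C@@H](CC)[C@@H](C1)C(CC)C(=O)O2 | intermediate (not isolated)
13 | (2S,4R)-2,5-diethyl-6-oxo-4-[(3S)-4-oxohexan-3-yl]oxane-2-carbaldehyde | CC[C@@]1(C=O)C[C@H]([C@H](CC)C(=O)CC)C(CC)C(=O)O1 | intermediate
14 | diethyl [(2E)-3-phenylprop-2-en-1-yl]phosphonate | CCOP(=O)(OCC)C/C=C/c1ccccc1 | starting material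
15 | diethyl [(1E)-1-phenylpent-1-en-3-yl]phosphonate (racemic) | CCOP(=O)(OCC)C(CC)/C=C/c1ccccc1 | intermediate
16 | (4R,6S)-3,6-diethyl-6-[(1E,3E)-2-ethyl-4-phenylbuta-1,3-dien-1-yl]-4-[(3S)-4-oxohexan-3-yl]oxan-2-one | CC[C@@]1(/C=C(\CC)/C=C/c2ccccc2)C[C@H]([C@H](CC)C(=O)CC)C(CC)C(=O)O1 | intermediate
17 | bis(trimethylsilyl) derivative of 16 (lactone ketene silyl acetal, ketone as silyl enol ether) | CCC1=C(O[Si](C)(C)C)O[C@](CC)(/C=C(\CC)/C=C/c2ccccc2)C[C@@H]1[C@H](CC)C(=CC)O[Si](C)(C)C | intermediate (not isolated)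
18 | trimethylsilyl ester of 19 with the ketone as its trimethylsilyl enol ether | CCC1=C[C@@](/C=C/c2ccccc2)(CC)[C@](CC)(C(=O)O[Si](C)(C)C)[C@H](C1)[C@H](CC)C(=CC)O[Si](C)(C)C | intermediate (not isolated)
19 | (1R,2S,6R)-1,2,4-triethyl-6-[(3S)-4-oxohexan-3-yl]-2-[(E)-2-phenylethenyl]cyclohex-3-ene-1-carboxylic acid | CCC1=C[C@@](/C=C/c2ccccc2)(CC)[C@](CC)(C(=O)O)[C@H](C1)[C@H](CC)C(=O)CC | intermediate
20 | α-trifluoroacetyl derivative of 19 (trifluoroacetyl on the ketone CH2) | CCC1=C[C@@](/C=C/c2ccccc2)(CC)[C@](CC)(C(=O)O)[C@H](C1)[C@H](CC)C(=O)C(C)C(=O)C(F)(F)F | intermediate (not isolated)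
21 | (1R,2S,6R)-6-[(3S)-5-diazo-4-oxohexan-3-yl]-1,2,4-triethyl-2-[(E)-2-phenylethenyl]cyclohex-3-ene-1-carboxylic acid | CCC1=C[C@@](/C=C/c2ccccc2)(CC)[C@](CC)(C(=O)O)[C@H](C1)[C@H](CC)C(=O)C(C)=[N+]=[N-] | intermediate
22 | trimethylsilyl ester of 21 | CCC1=C[C@@](/C=C/c2ccccc2)(CC)[C@](CC)(C(=O)O[Si](C)(C)C)[C@H](C1)[C@H](CC)C(=O)C(C)=[N+]=[N-] | intermediate (not isolated)
23 | trimethylsilyl ester of 24 | CCC1=C[C@@](/C=C/c2ccccc2)(CC)[C@](CC)(C(=O)O[Si](C)(C)C)[C@@H]2[C@@H]1[C@H](C)C(=O)[C@H]2CC | intermediate (not isolated)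
24 | (1S,3S,3aR,4R,5S,7aR)-3,4,5,7-tetraethyl-1-methyl-2-oxo-5-[(E)-2-phenylethenyl]-2,3,3a,4,5,7a-hexahydro-1H-indene-4-carboxylic acid | CCC1=C[C@@](/C=C/c2ccccc2)(CC)[C@](CC)(C(=O)O)[C@@H]2[C@@H]1[C@H](C)C(=O)[C@H]2CC | target

Total step count: 13. Longest linear sequence: 12 steps (steps 1–8 and 10–13; step 9 is a side branch).

Steps most likely to fail

Step 13 (key step). The carbenoid may be diverted into 1,2-hydride migration from the methyl group (vinyl ketone), or insertion may take the pseudo-axial C–H and give the cis ring fusion. The fallback replaces C–H insertion by an enolate alkylation with inversion at an sp3 carbon. It sets out from 19, which is methylated (MeI, K2CO3, DMF) to the methyl ester F1. Allylic oxidation (SeO2 cat., t-BuOOH, CH2Cl2) should hydroxylate the ring CH2 next to the ethyl-bearing alkene carbon on the face away from the side chain, giving the allylic alcohol F2. Ph3P/CCl4 converts it with inversion into the allylic chloride F3, now cis to the side chain. KN(SiMe3)2 (THF, −78 °C) forms the kinetic enolate at the ketone CH2, which displaces chloride from the rear (five-membered closure, inversion) and should give, after base equilibration, the trans-fused methyl ester F4. LiI in refluxing pyridine cleaves the ester, and the route is rejoined at 24.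

Step 11. The hindered boat rearrangement that joins two quaternary carbons may be outrun by enolate chemistry of the free ketone or by ionisation of the tertiary dienylic C–O bond. The fallback takes the ketone out of the rearrangement substrate. It sets out from 16: NaBH4 (MeOH, −40 °C) reduces only the ketone to the hydroxy lactone F5, and TBSOTf/2,6-lutidine gives the silyl ether F6 before translactonisation can occur. The same Ireland–Claisen conditions then need only one enolisation and should give the silyloxy acid F7. HF·pyridine liberates the hydroxy acid F8, and Dess–Martin periodinane oxidises it to the keto acid, so the route is rejoined at 19.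

Step 10. The allylic phosphonate carbanion may react through its γ-carbon, or the new trisubstituted alkene may form with poor E/Z control. The fallback builds the diene in two stereochemically safer olefinations. It sets out from 13: the stabilised ylide 2-(triphenylphosphoranylidene)butanal (toluene, 90 °C) should give the (E)-2-ethyl enal F9, and diethyl benzylphosphonate/NaH (THF, 0 °C) then adds the (E)-styryl unit, so the route is rejoined at 16.

Further compounds
F1 | step 13 | methyl (1R,2S,6R)-1,2,4-triethyl-6-[(3S)-4-oxohexan-3-yl]-2-[(E)-2-phenylethenyl]cyclohex-3-ene-1-carboxylate | CCC1=C[C@@](/C=C/c2ccccc2)(CC)[C@](CC)(C(=O)OC)[C@H](C1)[C@H](CC)C(=O)CC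
F2 | step 13 | 5-hydroxy derivative of F1 (hydroxyl on the allylic ring carbon, trans to the C6 side chain) | CCC1=C[C@@](/C=C/c2ccccc2)(CC)[C@](CC)(C(=O)OC)[C@H]([C@@H]1O)[C@H](CC)C(=O)CC
F3 | step 13 | 5-chloro derivative of F1 (chlorine cis to the C6 side chain) | CCC1=C[C@@](/C=C/c2ccccc2)(CC)[C@](CC)(C(=O)OC)[C@H]([C@H]1Cl)[C@H](CC)C(=O)CC
F4 | step 13 | methyl ester of 24 | CCC1=C[C@@](/C=C/c2ccccc2)(CC)[C@](CC)(C(=O)OC)[C@@H]2[C@@H]1[C@H](C)C(=O)[C@H]2CC
F5 | step 11 | (4R,6S)-3,6-diethyl-6-[(1E,3E)-2-ethyl-4-phenylbuta-1,3-dien-1-yl]-4-[(3S)-4-hydroxyhexan-3-yl]oxan-2-one (carbinol epimers) | CC[C@@]1(/C=C(\CC)/C=C/c2ccccc2)C[C@H]([C@H](CC)C(O)CC)C(CC)C(=O)O1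
F6 | step 11 | tert-butyldimethylsilyl ether of F5 | CC[C@@]1(/C=C(\CC)/C=C/c2ccccc2)C[C@H]([C@H](CC)C(O[Si](C)(C)C(C)(C)C)CC)C(CC)C(=O)O1
F7 | step 11 | (1R,2S,6R)-6-[(3S)-4-(tert-butyldimethylsilyloxy)hexan-3-yl]-1,2,4-triethyl-2-[(E)-2-phenylethenyl]cyclohex-3-ene-1-carboxylic acid | CCC1=C[C@@](/C=C/c2ccccc2)(CC)[C@](CC)(C(=O)O)[C@H](C1)[C@H](CC)C(O[Si](C)(C)C(C)(C)C)CC
F8 | step 11 | (1R,2S,6R)-1,2,4-triethyl-6-[(3S)-4-hydroxyhexan-3-yl]-2-[(E)-2-phenylethenyl]cyclohex-3-ene-1-carboxylic acid | CCC1=C[C@@](/C=C/c2ccccc2)(CC)[C@](CC)(C(=O)O)[C@H](C1)[C@H](CC)C(O)CC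
F9 | step 10 | (2E)-2-ethyl-3-[(2S,4R)-2,5-diethyl-6-oxo-4-[(3S)-4-oxohexan-3-yl]oxan-2-yl]prop-2-enal | CC[C@@]1(/C=C(\CC)C=O)C[C@H]([C@H](CC)C(=O)CC)C(CC)C(=O)O1
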